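**Plan** (benzofuranone numbering for the target: O1, C2, C3, C3a, C4–C7, C7a)

1. Retrosynthetically the C6/C7 catechol is masked as a diphenylmethylene ketal; the Z-benzylidene lactone is then cut in one operation at O1–C2, C2–C3 and the exocyclic CH–Ph bond.
2. This cut is possible because O1 sits on C7a directly beside C3a, which carries the two-carbon unit C3=CH: the atoms O1, C2, C3 and CHPh of the lactone ring correspond to an ortho-ethynylphenol, CO and a phenyl donor.
3. Further cuts are C3a–alkyne (Sonogashira on an ortho-iodophenol), C5–acyl (aryllithium plus Weinreb amide) and the C4 methoxy oxygen, traced to an aldehyde carbon (Baeyer–Villiger); this leads back to 3,4,5-trihydroxybenzaldehyde.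
4. Forward, the dioxole ring is made first, the benzene ring is then substituted position by position (OMe, acyl, I, ethynyl), the lactone ring closes in the carbonylative three-component step, and ketal hydrolysis ends the route.
5. There is no stereocentre; the Z alkene is the only stereo-element and comes from syn aryloxycarbonyl-palladation followed by stereoretentive phenyl transfer. It is also the isomer that keeps phenyl away from the C4 methoxy group.

Key step: step 11

**Route**

Step 1
Reactants: 1 3-phenylpropanoyl chloride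
Product: 2 N-methoxy-N-methyl-3-phenylpropanamide
Conditions: MeNHOMe·HCl, pyridine, CH2Cl2, 0 °C → rt
Reagents that add atoms: N,O-dimethylhydroxylamine hydrochloride, CNOC.Cl
Why: Nucleophilic acyl substitution of the acid chloride by the hydroxylamine nitrogen should give the Weinreb amide, pyridine taking up the hydrogen chloride.

Step 2
Reactants: 3 3,4,5-trihydroxybenzaldehyde
Product: 4 7-hydroxy-2,2-diphenyl-1,3-benzodioxole-5-carbaldehyde
Conditions: Ph2CCl2, Ph2O, 175 °C
Reagents that add atoms: dichlorodiphenylmethane, ClC(Cl)(c1ccccc1)c1ccccc1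
Why: Catechol ketalisation with a gem-dichloride closes the five-membered dioxole on two neighbouring hydroxyls, and since the pyrogallol is symmetric either adjacent pair gives the same product with one phenol left free.

Step 3
Reactants: 4 7-hydroxy-2,2-diphenyl-1,3-benzodioxole-5-carbaldehyde
Product: 5 2,2-diphenyl-7-[(triisopropylsilyl)oxy]-1,3-benzodioxole-5-carbaldehyde
Conditions: iPr3SiCl, imidazole, DMF, rt
Reagents that add atoms: triisopropylsilyl chloride, CC(C)[Si](Cl)(C(C)C)C(C)C
Why: Imidazole-promoted O-silylation caps the remaining phenol with a bulky, weakly coordinating group that should survive peracid, carbonate and butyllithium and will not direct the later metalation.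

Step 4
Reactants: 5 2,2-diphenyl-7-[(triisopropylsilyl)oxy]-1,3-benzodioxole-5-carbaldehyde
Product: 7 2,2-diphenyl-7-[(triisopropylsilyl)oxy]-1,3-benzodioxol-5-ol, via aryl formate 6 (not isolated)
Conditions: mCPBA, CH2Cl2, 0 °C → rt; then Et3N, MeOH, rt
Reagents that add atoms: 3-chloroperoxybenzoic acid, OOC(=O)c1cccc(Cl)c1
Why: Baeyer–Villiger oxidation of an electron-rich benzaldehyde, in which the aryl group migrates with help from the para ring oxygen, followed by methanolysis of the labile formate, should deliver the phenol.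

Step 5
Reactants: 7 2,2-diphenyl-7-[(triisopropylsilyl)oxy]-1,3-benzodioxol-5-ol
Product: 8 triisopropyl[(6-methoxy-2,2-diphenyl-1,3-benzodioxol-4-yl)oxy]silane
Conditions: MeI, K2CO3, acetone, 40 °C
Reagents that add atoms: iodomethane, CI
Why: Williamson O-methylation of the only free phenol installs the future C4 methoxy group.

Step 6
Reactants: 8 triisopropyl[(6-methoxy-2,2-diphenyl-1,3-benzodioxol-4-yl)oxy]silane; 2 N-methoxy-N-methyl-3-phenylpropanamide
Product: 10 1-{5-methoxy-2,2-diphenyl-7-[(triisopropylsilyl)oxy]-1,3-benzodioxol-4-yl}-3-phenylpropan-1-one, via aryllithium 9 (not isolated)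
Conditions: n-BuLi, THF, −78 → 0 °C; then 2, −78 °C → rt; aq NH4Cl
Reagents that add atoms: none
Why: Directed ortho-metalation should occur at the ring CH flanked by the methoxy group and the dioxole oxygen (two coordinating oxygens, whereas the other CH is shielded by the non-directing silyloxy group), and the Weinreb ketone synthesis then stops at the ketone because its chelated tetrahedral adduct does not collapse before work-up.

Step 7
Reactants: 10 1-{5-methoxy-2,2-diphenyl-7-[(triisopropylsilyl)oxy]-1,3-benzodioxol-4-yl}-3-phenylpropan-1-one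
Product: 11 1-(7-hydroxy-5-methoxy-2,2-diphenyl-1,3-benzodioxol-4-yl)-3-phenylpropan-1-one
Conditions: Bu4NF, AcOH, THF, 0 °C
Reagents that add atoms: none
Why: Fluoride-induced cleavage of the aryl silyl ether, buffered by acetic acid so that neither phenoxide nor enolate chemistry interferes, should free the phenol.

Step 8
Reactants: 11 1-(7-hydroxy-5-methoxy-2,2-diphenyl-1,3-benzodioxol-4-yl)-3-phenylpropan-1-one
Product: 12 1-(7-hydroxy-6-iodo-5-methoxy-2,2-diphenyl-1,3-benzodioxol-4-yl)-3-phenylpropan-1-one
Conditions: NIS, MeCN, 0 °C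
Reagents that add atoms: N-iodosuccinimide, O=C1CCC(=O)N1I
Why: Electrophilic aromatic iodination of a phenol can only take place at the single unsubstituted ring position, which is ortho to the hydroxyl and activated by three oxygens.

Step 9
Reactants: 12 1-(7-hydroxy-6-iodo-5-methoxy-2,2-diphenyl-1,3-benzodioxol-4-yl)-3-phenylpropan-1-one; 13 trimethylsilylacetylene
Product: 14 1-{7-hydroxy-5-methoxy-2,2-diphenyl-6-[(trimethylsilyl)ethynyl]-1,3-benzodioxol-4-yl}-3-phenylpropan-1-one
Conditions: PdCl2(PPh3)2 (5 mol %), CuI (10 mol %), Et3N, THF, 40 °C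
Reagents that add atoms: none
Why: Sonogashira coupling of an ortho-iodophenol with a silyl-capped alkyne should proceed at the aryl iodide, the trimethylsilyl group preventing double coupling and slowing 5-endo cyclisation to a benzofuran.

Step 10
Reactants: 14 1-{7-hydroxy-5-methoxy-2,2-diphenyl-6-[(trimethylsilyl)ethynyl]-1,3-benzodioxol-4-yl}-3-phenylpropan-1-one
Product: 15 1-(6-ethynyl-7-hydroxy-5-methoxy-2,2-diphenyl-1,3-benzodioxol-4-yl)-3-phenylpropan-1-one
Conditions: K2CO3 (20 mol %), MeOH–THF, 0 °C → rt
Reagents that add atoms: none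
Why: Methoxide-mediated protodesilylation of the alkynylsilane is expected under conditions too mild for base-induced cyclisation of the ethynylphenol.

Step 11
Reactants: 15 1-(6-ethynyl-7-hydroxy-5-methoxy-2,2-diphenyl-1,3-benzodioxol-4-yl)-3-phenylpropan-1-one; 16 carbon monoxide; 17 phenylboronic acid
Product: 18 (3Z)-3-benzylidene-4-methoxy-5-(3-phenylpropanoyl)-6,7-[(diphenylmethylene)dioxy]-1-benzofuran-2(3H)-one
Conditions: Pd(OAc)2 (10 mol %), 1,4-benzoquinone (1.5 equiv), NaOAc (20 mol %), CO (5 bar), wet 1,4-dioxane, 40 °C, PhB(OH)2 added over 6 h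
Reagents that add atoms: none
Why: Proposed new method: the phenoxide binds divalent palladium and CO inserts into the Pd–O bond to give an aryloxycarbonyl–palladium species, which adds syn across the ortho alkyne (O1–C2 and C2–C3 formed, lactone closed 5-exo-dig) and leaves a vinylpalladium cis to the new carbonyl; transmetalation from PhB(OH)2 and reductive elimination then form the CH–Ph bond with retention, and benzoquinone returns zerovalent palladium to the divalent state. The closest known reaction types are the oxidative alkoxycarbonylative cyclisation of alkynols to α-alkylidene lactones and the carbamoyl-palladation/Suzuki cascades that give 3-alkylideneoxindoles. No stereocentre is formed; the Z geometry follows from syn insertion and stereoretentive coupling, and it is also the less strained isomer because only hydrogen faces the C4 methoxy group. The step needs carbonylative 5-exo closure to outrun 5-endo oxypalladation to a benzofuran, premature phenyl transfer (aryl benzoate, biphenyl) and oxidative coupling at the alkyne C–H bond. CO pressure, a copper-free carboxylate-ligated catalyst and slow addition of the boronic acid are chosen for this, and the substrate helps because its only free hydroxyl is held next to the alkyne while the catechol is locked in the ketal and cannot be oxidised by the quinone.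

Step 12
Reactants: 18 (3Z)-3-benzylidene-4-methoxy-5-(3-phenylpropanoyl)-6,7-[(diphenylmethylene)dioxy]-1-benzofuran-2(3H)-one
Product: 19 target
Conditions: AcOH–H2O (4:1), 80 °C
Reagents that add atoms: none
Why: Acid hydrolysis of the diaryl ketal through its stabilised diphenyl-substituted oxocarbenium ion should release the catechol and benzophenone, while the aryl lactone and the conjugated Z alkene are expected to tolerate aqueous acid.

**Compound list**

1 | 3-phenylpropanoyl chloride | O=C(Cl)CCc1ccccc1 | starting material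
2 | N-methoxy-N-methyl-3-phenylpropanamide | CON(C)C(=O)CCc1ccccc1 | intermediate
3 | 3,4,5-trihydroxybenzaldehyde | O=Cc1cc(O)c(O)c(O)c1 | starting material
4 | 7-hydroxy-2,2-diphenyl-1,3-benzodioxole-5-carbaldehyde | O=Cc1cc(O)c2OC(c3ccccc3)(c3ccccc3)Oc2c1 | intermediate
5 | 2,2-diphenyl-7-[(triisopropylsilyl)oxy]-1,3-benzodioxole-5-carbaldehyde | O=Cc1cc(O[Si](C(C)C)(C(C)C)C(C)C)c2OC(c3ccccc3)(c3ccccc3)Oc2c1 | intermediate
6 | 2,2-diphenyl-7-[(triisopropylsilyl)oxy]-1,3-benzodioxol-5-yl formate (not isolated) | O=COc1cc(O[Si](C(C)C)(C(C)C)C(C)C)c2OC(c3ccccc3)(c3ccccc3)Oc2c1 | intermediate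
7 | 2,2-diphenyl-7-[(triisopropylsilyl)oxy]-1,3-benzodioxol-5-ol | Oc1cc(O[Si](C(C)C)(C(C)C)C(C)C)c2OC(c3ccccc3)(c3ccccc3)Oc2c1 | intermediate
8 | triisopropyl[(6-methoxy-2,2-diphenyl-1,3-benzodioxol-4-yl)oxy]silane | COc1cc(O[Si](C(C)C)(C(C)C)C(C)C)c2OC(c3ccccc3)(c3ccccc3)Oc2c1 | intermediate
9 | {5-methoxy-2,2-diphenyl-7-[(triisopropylsilyl)oxy]-1,3-benzodioxol-4-yl}lithium (not isolated) | [Li]c1c(OC)cc(O[Si](C(C)C)(C(C)C)C(C)C)c2OC(c3ccccc3)(c3ccccc3)Oc12 | intermediate
10 | 1-{5-methoxy-2,2-diphenyl-7-[(triisopropylsilyl)oxy]-1,3-benzodioxol-4-yl}-3-phenylpropan-1-one | COc1cc(O[Si](C(C)C)(C(C)C)C(C)C)c2OC(c3ccccc3)(c3ccccc3)Oc2c1C(=O)CCc1ccccc1 | intermediate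
11 | 1-(7-hydroxy-5-methoxy-2,2-diphenyl-1,3-benzodioxol-4-yl)-3-phenylpropan-1-one | COc1cc(O)c2OC(c3ccccc3)(c3ccccc3)Oc2c1C(=O)CCc1ccccc1 | intermediate
12 | 1-(7-hydroxy-6-iodo-5-methoxy-2,2-diphenyl-1,3-benzodioxol-4-yl)-3-phenylpropan-1-one | COc1c(I)c(O)c2OC(c3ccccc3)(c3ccccc3)Oc2c1C(=O)CCc1ccccc1 | intermediate
13 | trimethylsilylacetylene | C#C[Si](C)(C)C | starting material
14 | 1-{7-hydroxy-5-methoxy-2,2-diphenyl-6-[(trimethylsilyl)ethynyl]-1,3-benzodioxol-4-yl}-3-phenylpropan-1-one | COc1c(C#C[Si](C)(C)C)c(O)c2OC(c3ccccc3)(c3ccccc3)Oc2c1C(=O)CCc1ccccc1 | intermediate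
15 | 1-(6-ethynyl-7-hydroxy-5-methoxy-2,2-diphenyl-1,3-benzodioxol-4-yl)-3-phenylpropan-1-one | C#Cc1c(O)c2OC(c3ccccc3)(c3ccccc3)Oc2c(C(=O)CCc2ccccc2)c1OC | intermediate
16 | carbon monoxide | [C-]#[O+] | starting material
17 | phenylboronic acid | OB(O)c1ccccc1 | starting material
18 | (3Z)-3-benzylidene-4-methoxy-5-(3-phenylpropanoyl)-6,7-[(diphenylmethylene)dioxy]-1-benzofuran-2(3H)-one | COc1c(C(=O)CCc2ccccc2)c2OC(c3ccccc3)(c3ccccc3)Oc2c2OC(=O)/C(=C\c3ccccc3)c12 | intermediate
19 | (3Z)-3-benzylidene-6,7-dihydroxy-4-methoxy-5-(3-phenylpropanoyl)-1-benzofuran-2(3H)-one | COc1c(C(=O)CCc2ccccc2)c(O)c(O)c2c1/C(=C/c1ccccc1)C(=O)O2 | target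

**Step count**

Total steps: 12. Longest linear sequence: 11 (steps 2 to 12; step 1 is a one-step side branch).

**Steps most likely to fail, with fallbacks**

Step 11. The phenol may add to the palladium-bound alkyne in a 5-endo sense before CO has inserted. Phenyl may also reach palladium first and be lost as an aryl benzoate or as biphenyl, or the terminal alkyne may couple oxidatively at its C–H bond. The fallback sets out from iodophenol 12 and returns to the route at 18, bypassing 14 and 15. Commercial methyl 3-phenylpropiolate is hydrostannylated with Bu3SnH and Pd(PPh3)4 in THF (syn addition, tin α to the ester) to give methyl (E)-3-phenyl-2-(tributylstannyl)prop-2-enoate F1. Stille coupling of this stannane with 12 (Pd(PPh3)4, CuI, DMF, 50 °C) should proceed with retention of alkene geometry to methyl (Z)-2-[7-hydroxy-5-methoxy-2,2-diphenyl-4-(3-phenylpropanoyl)-1,3-benzodioxol-6-yl]-3-phenylprop-2-enoate F2, in which phenyl already stands cis to the ester carbonyl. Warming F2 with catalytic TsOH in toluene should close the lactone onto the neighbouring phenol with loss of methanol and give 18.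

Step 6. Metalation may take place in part at the CH between the methoxy and silyloxy groups, followed by silyl migration from oxygen to carbon. The hindered aryllithium may also deprotonate the amide at its α-carbon instead of adding to it. The fallback sets out from 8 and returns at 10. Bromination with N-bromosuccinimide in MeCN at 0 °C is expected to attack the less hindered position para to the silyloxy group and give [(7-bromo-6-methoxy-2,2-diphenyl-1,3-benzodioxol-4-yl)oxy]triisopropylsilane F3, whose constitution can be checked and purified at this stage. Bromine–lithium exchange with n-BuLi in THF at −78 °C then generates aryllithium 9 at a site fixed by the halogen. Addition to 3-phenylpropanal, which is a better electrophile than the amide, should give racemic 1-{5-methoxy-2,2-diphenyl-7-[(triisopropylsilyl)oxy]-1,3-benzodioxol-4-yl}-3-phenylpropan-1-ol F4, and Dess–Martin oxidation of F4 leads to ketone 10.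

Step 9. The free phenoxide next to the reacting carbon may cyclise onto the coupled alkyne under copper and palladium to a benzofuran, or it may bind the catalyst so that alkyne homocoupling competes with a slow coupling at the doubly ortho-substituted iodide. The fallback sets out from 12 and returns at 15. The phenol is masked with Ac2O and pyridine as 5-iodo-6-methoxy-2,2-diphenyl-7-(3-phenylpropanoyl)-1,3-benzodioxol-4-yl acetate F5, which is no longer nucleophilic at oxygen and is a better partner for oxidative addition. Sonogashira coupling with 13 (PdCl2(PPh3)2, CuI, Et3N, THF) should give 6-methoxy-2,2-diphenyl-7-(3-phenylpropanoyl)-5-[(trimethylsilyl)ethynyl]-1,3-benzodioxol-4-yl acetate F6. Treatment of F6 with K2CO3 in MeOH removes the acetate and the silyl group together and gives ethynylphenol 15, so step 10 is absorbed.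

**Further compounds**

F1 | step 11 | methyl (E)-3-phenyl-2-(tributylstannyl)prop-2-enoate | COC(=O)/C(=C\c1ccccc1)[Sn](CCCC)(CCCC)CCCC
F2 | step 11 | methyl (Z)-2-[7-hydroxy-5-methoxy-2,2-diphenyl-4-(3-phenylpropanoyl)-1,3-benzodioxol-6-yl]-3-phenylprop-2-enoate | COC(=O)/C(=C\c1ccccc1)c1c(O)c2OC(c3ccccc3)(c3ccccc3)Oc2c(C(=O)CCc2ccccc2)c1OC
F3 | step 6 | [(7-bromo-6-methoxy-2,2-diphenyl-1,3-benzodioxol-4-yl)oxy]triisopropylsilane | COc1cc(O[Si](C(C)C)(C(C)C)C(C)C)c2OC(c3ccccc3)(c3ccccc3)Oc2c1Br
F4 | step 6 | 1-{5-methoxy-2,2-diphenyl-7-[(triisopropylsilyl)oxy]-1,3-benzodioxol-4-yl}-3-phenylpropan-1-ol (racemic) | COc1cc(O[Si](C(C)C)(C(C)C)C(C)C)c2OC(c3ccccc3)(c3ccccc3)Oc2c1C(O)CCc1ccccc1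
F5 | step 9 | 5-iodo-6-methoxy-2,2-diphenyl-7-(3-phenylpropanoyl)-1,3-benzodioxol-4-yl acetate | CC(=O)Oc1c(I)c(OC)c(C(=O)CCc2ccccc2)c2OC(c3ccccc3)(c3ccccc3)Oc12
F6 | step 9 | 6-methoxy-2,2-diphenyl-7-(3-phenylpropanoyl)-5-[(trimethylsilyl)ethynyl]-1,3-benzodioxol-4-yl acetate | CC(=O)Oc1c(C#C[Si](C)(C)C)c(OC)c(C(=O)CCc2ccccc2)c2OC(c3ccccc3)(c3ccccc3)Oc12
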